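**Plan**
Locants: ring C1 (carbinol), C2, C3, C4 (CBr–CH3), C5 (CHCl), C6; chain C7 (=CH2), C8, C9 (CHOH), C10=C11.
Retrosynthesis: cut C8–C9 (allylsilane + 3-methylbut-2-enal). Take C7 and its two CH2 groups back to an ester carbon. Interchange and then remove the two halogens (C4=C5 alkene). Finally cut C2–C3 and C6–C1 together.
Enabling feature: the vicinal dihalide C4–C5 of the carbocycle is a masked alkene, so C3–C4(CH3)=C5–C6 is isoprene. C1–C2, with an oxygen and the sp2 carbon C7 on C1 para to C4, is an α-oxyacrylate. Such a cyclohexene is a Diels–Alder adduct.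
Forward: (S)-lactic acid gives a chiral 5-methylidene-1,3-dioxolan-4-one, a temporary ring that serves as activator and oxygen carrier. The cycloaddition builds the carbocycle as a spirobicycle, and halogenation follows while this is the only alkene. The acetal ring is then cleaved, its carbonyl carbon becomes C7, and the chain is joined there.
Stereochemistry: lactic acid centre → acetal carbon → C1 (face shielding by tert-butyl) → C4 and C5 (trans-diaxial bromochlorination, then stereospecific halogen interchange). C9 comes from a chiral boron Lewis acid.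

Key step: step 3

Remark: "face of O1" means the face of the carbocycle that carries the C1 oxygen. In the target Br lies on this face, and Cl, the C4 methyl group and C7 lie on the other.

Step 1
Reactants: 1 (S)-lactic acid; 2 pivalaldehyde
Product: 3 (2S,5S)-2-tert-butyl-5-methyl-1,3-dioxolan-4-one (cis)
Conditions: TsOH·H2O (cat.), pentane, Dean–Stark, reflux; recrystallisation from pentane/Et2O, −78 °C
Reagents that add atoms: none
Why: Acid-catalysed acetalisation of the α-hydroxy acid with removal of water gives the dioxolanone with the acetal centre set cis to the methyl group under thermodynamic control (self-regeneration of stereocentres), and crystallisation removes the trans isomer, which would otherwise end as the enantiomeric dienophile.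

Step 2
Reactants: 3 (2S,5S)-2-tert-butyl-5-methyl-1,3-dioxolan-4-one
Product: 5 (2S)-2-tert-butyl-5-methylidene-1,3-dioxolan-4-one, via tertiary bromide 4 (not isolated)
Conditions: NBS, 2,2'-azobis(isobutyronitrile) (cat.), PhCF3, reflux; filter; then Et3N, 0 °C to rt
Reagents that add atoms: N-bromosuccinimide, O=C1CCC(=O)N1Br (its bromine is held only in 4 and leaves again)
Why: Wohl–Ziegler bromination of the captodatively activated C5–H and E2 loss of HBr towards the methyl group give the exocyclic alkene, which erases the lactic acid centre while the untouched acetal centre keeps the chiral information.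

Step 3
Reactants: 5 (2S)-2-tert-butyl-5-methylidene-1,3-dioxolan-4-one; 6 isoprene
Product: 7 (2S,5R)-2-tert-butyl-8-methyl-1,3-dioxaspiro[4.5]dec-7-en-4-one
Conditions: 6 (excess), 2,6-di-tert-butyl-4-methylphenol (cat.), toluene, sealed tube, 110 °C
Reagents that add atoms: none
Why: A concerted, suprafacial, normal-electron-demand [4+2] cycloaddition joins the s-cis form of 6 to the exocyclic C=C of 5, whose LUMO is lowered by the lactone carbonyl group and which is held s-cis and strained by the five-membered ring. The closest known reaction type is the thermal Diels–Alder reaction of 5-methylidene-1,3-dioxolan-4-ones and related α-oxyacrylates with cyclic and acyclic 1,3-dienes. One ring is closed, the cyclohexene, by an intermolecular six-electron closure in which the dienophile CH2 (C2) bonds to the isoprene CH2 next to the methyl-bearing carbon (C3) and the dienophile α-carbon (C1) bonds to the other isoprene CH2 (C6), so that C1 becomes the spiro atom. The only new stereocentre, C1, is controlled by the tert-butyl group on the acetal carbon, which blocks one face of the nearly flat dioxolanone so that C6 is attached anti to it, and because 6 has no substituents at its termini, endo and exo approach on that face give the same product. The selectivity still needed is para over meta orientation, secured by matching the largest HOMO coefficient of 6 (the CH2 next to C–CH3) with the largest LUMO coefficient of 5 (its CH2), and the lesser meta pathway is dealt with by chromatography or crystallisation. Acid-free conditions keep the acetal centre from epimerising, and the phenol suppresses radical polymerisation of both partners.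

Step 4
Reactants: 7 (2S,5R)-2-tert-butyl-8-methyl-1,3-dioxaspiro[4.5]dec-7-en-4-one
Product: 8 (2S,5R,7R,8R)-7-bromo-2-tert-butyl-8-chloro-8-methyl-1,3-dioxaspiro[4.5]decan-4-one (Br on C5 on the face of O1, Cl on C4 on the opposite face)
Conditions: NBS + HCl (Et2O solution), CH2Cl2, −40 °C (BrCl formed in the flask); then 7, −78 °C, dark
Reagents that add atoms: N-bromosuccinimide, O=C1CCC(=O)N1Br; hydrogen chloride, Cl
Why: Anti bromochlorination through reversibly formed bromonium ions, opened by chloride at the tertiary carbon (Markovnikov) and trans-diaxially (Fürst–Plattner rule) in the half-chair that keeps the lactone carbonyl carbon equatorial and O1 axial, should place Br on C5 on the face of O1 and Cl on C4 on the other face, with the acetal oxygen too poorly nucleophilic to intercept the bromonium ion.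

Step 5
Reactants: 8 (2S,5R,7R,8R)-7-bromo-2-tert-butyl-8-chloro-8-methyl-1,3-dioxaspiro[4.5]decan-4-one
Product: 9 (2S,5R,7S,8S)-8-bromo-2-tert-butyl-7-chloro-8-methyl-1,3-dioxaspiro[4.5]decan-4-one
Conditions: MeCN, 2,6-di-tert-butylpyridine (5 mol %), sealed tube, 95 °C, dark; recovered 8 resubmitted
Reagents that add atoms: none
Why: This is the thermal dyotropic 1,2-interchange of antiperiplanar vicinal halogens (the diaxial-to-diequatorial rearrangement known for trans-diaxial 1,2-dihalocyclohexanes such as steroidal 5,6-dihalides), in which each halogen migrates on its own face with inversion at both carbons, so that Br reaches tertiary C4 and Cl reaches secondary C5 with the trans relation kept, helped by loss of the syn-diaxial Br/O1 contact and by better solvation of the more polar diequatorial dihalide.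

Step 6
Reactants: 9 (2S,5R,7S,8S)-8-bromo-2-tert-butyl-7-chloro-8-methyl-1,3-dioxaspiro[4.5]decan-4-one
Product: 10 methyl (1R,3S,4S)-4-bromo-3-chloro-1-hydroxy-4-methylcyclohexane-1-carboxylate
Conditions: MeOH, TsOH·H2O (cat.), 50 °C
Reagents that add atoms: methanol, CO
Why: Acid-catalysed transesterification of the acylal-type lactone removes the temporary ring as pivalaldehyde without touching a stereocentre, and the tertiary bromide should survive because the adjacent C–Cl dipole strongly retards its ionisation.

Step 7
Reactants: 10 methyl (1R,3S,4S)-4-bromo-3-chloro-1-hydroxy-4-methylcyclohexane-1-carboxylate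
Product: 11 methyl (1R,3S,4S)-4-bromo-3-chloro-4-methyl-1-(triethylsilyloxy)cyclohexane-1-carboxylate
Conditions: Et3SiOTf, 2,6-lutidine, CH2Cl2, 0 °C
Reagents that add atoms: triethylsilyl triflate, CC[Si](CC)(CC)OS(=O)(=O)C(F)(F)F
Why: Silylation of a hindered tertiary alcohol with a silyl triflate and a non-nucleophilic base is standard and masks the alkoxide that would otherwise desilylate the α-silyl ketone stage of the next step.

Step 8
Reactants: 11 methyl (1R,3S,4S)-4-bromo-3-chloro-4-methyl-1-(triethylsilyloxy)cyclohexane-1-carboxylate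
Product: 13 {2-[(1R,3S,4S)-4-bromo-3-chloro-4-methyl-1-(triethylsilyloxy)cyclohexyl]prop-2-en-1-yl}trimethylsilane, via bis(silylmethyl)carbinol 12 (not isolated)
Conditions: Me3SiCH2MgCl, CeCl3 (anhydrous), THF, −78 °C to rt; aq. NH4Cl; then SiO2, CH2Cl2, rt
Reagents that add atoms: (trimethylsilylmethyl)magnesium chloride, C[Si](C)(C)C[Mg]Cl
Why: Double addition of the weakly basic organocerium reagent to the ester and acid-induced Peterson elimination of one β-hydroxysilane arm is the established conversion of an ester into a 2-substituted allylsilane, and the low basicity of the reagent together with the diequatorial (not antiperiplanar) halogens should spare the dihalide.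

Step 9
Reactants: 13 {2-[(1R,3S,4S)-4-bromo-3-chloro-4-methyl-1-(triethylsilyloxy)cyclohexyl]prop-2-en-1-yl}trimethylsilane; 14 3-methylbut-2-enal
Product: 15 {[(4S)-2-[(1R,3S,4S)-4-bromo-3-chloro-4-methyl-1-(triethylsilyloxy)cyclohexyl]-6-methylhepta-1,5-dien-4-yl]oxy}trimethylsilane
Conditions: (acyloxy)borane formed from (2S,3S)-2-O-(2,6-diisopropoxybenzoyl)tartaric acid and BH3·THF (20 mol %), EtCN, −78 °C; neutral work-up
Reagents that add atoms: none
Why: In this catalytic enantioselective Hosomi–Sakurai allylation the =CH2 terminus of the allylsilane attacks the boron-bound enal 1,2 through an open transition state and the silyl group passes to oxygen, a construction well known for simple 2-substituted allylsilanes and enals, and the catalyst antipode from (2S,3S)-tartaric acid should expose the Si face and set (S)-C9 under catalyst control because the resident centres are remote.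

Step 10
Reactants: 15 {[(4S)-2-[(1R,3S,4S)-4-bromo-3-chloro-4-methyl-1-(triethylsilyloxy)cyclohexyl]-6-methylhepta-1,5-dien-4-yl]oxy}trimethylsilane
Product: 16 (1R,3S,4S)-4-bromo-3-chloro-1-[(4S)-4-hydroxy-6-methylhepta-1,5-dien-2-yl]-4-methylcyclohexan-1-ol
Conditions: HF·pyridine, pyridine, THF, 0 °C to rt
Reagents that add atoms: none
Why: Buffered fluoride cleavage of both silyl ethers touches no stereocentre and avoids both base-induced loss of HBr from the tertiary bromide and acid-induced ionisation of the allylic alcohol.

**Compound list**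
1 | (S)-lactic acid | C[C@H](O)C(=O)O | starting material
2 | pivalaldehyde | CC(C)(C)C=O | starting material
3 | (2S,5S)-2-tert-butyl-5-methyl-1,3-dioxolan-4-one | C[C@@H]1O[C@H](C(C)(C)C)OC1=O | intermediate
4 | 5-bromo-2-tert-butyl-5-methyl-1,3-dioxolan-4-one, Br trans to tert-butyl (descriptors 2R,5R; the acetal centre is unchanged in space) | C[C@]1(Br)O[C@H](C(C)(C)C)OC1=O | intermediate
5 | (2S)-2-tert-butyl-5-methylidene-1,3-dioxolan-4-one | C=C1O[C@H](C(C)(C)C)OC1=O | intermediate
6 | isoprene | C=CC(C)=C | starting material
7 | (2S,5R)-2-tert-butyl-8-methyl-1,3-dioxaspiro[4.5]dec-7-en-4-one | O=C1O[C@@H](C(C)(C)C)O[C@@]12CCC(C)=CC2 | intermediate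
8 | (2S,5R,7R,8R)-7-bromo-2-tert-butyl-8-chloro-8-methyl-1,3-dioxaspiro[4.5]decan-4-one | O=C1O[C@@H](C(C)(C)C)O[C@@]12CC[C@@](C)(Cl)[C@H](Br)C2 | intermediate
9 | (2S,5R,7S,8S)-8-bromo-2-tert-butyl-7-chloro-8-methyl-1,3-dioxaspiro[4.5]decan-4-one | O=C1O[C@@H](C(C)(C)C)O[C@@]12CC[C@](C)(Br)[C@@H](Cl)C2 | intermediate
10 | methyl (1R,3S,4S)-4-bromo-3-chloro-1-hydroxy-4-methylcyclohexane-1-carboxylate | COC(=O)[C@@]1(O)CC[C@](C)(Br)[C@@H](Cl)C1 | intermediate
11 | methyl (1R,3S,4S)-4-bromo-3-chloro-4-methyl-1-(triethylsilyloxy)cyclohexane-1-carboxylate | COC(=O)[C@@]1(O[Si](CC)(CC)CC)CC[C@](C)(Br)[C@@H](Cl)C1 | intermediate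
12 | 2-[(1R,3S,4S)-4-bromo-3-chloro-4-methyl-1-(triethylsilyloxy)cyclohexyl]-1,3-bis(trimethylsilyl)propan-2-ol | C[Si](C)(C)CC(O)(C[Si](C)(C)C)[C@@]1(O[Si](CC)(CC)CC)CC[C@](C)(Br)[C@@H](Cl)C1 | intermediate
13 | {2-[(1R,3S,4S)-4-bromo-3-chloro-4-methyl-1-(triethylsilyloxy)cyclohexyl]prop-2-en-1-yl}trimethylsilane | C=C(C[Si](C)(C)C)[C@@]1(O[Si](CC)(CC)CC)CC[C@](C)(Br)[C@@H](Cl)C1 | intermediate
14 | 3-methylbut-2-enal | CC(C)=CC=O | starting material
15 | {[(4S)-2-[(1R,3S,4S)-4-bromo-3-chloro-4-methyl-1-(triethylsilyloxy)cyclohexyl]-6-methylhepta-1,5-dien-4-yl]oxy}trimethylsilane | C=C(C[C@H](O[Si](C)(C)C)C=C(C)C)[C@@]1(O[Si](CC)(CC)CC)CC[C@](C)(Br)[C@@H](Cl)C1 | intermediate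
16 | (1R,3S,4S)-4-bromo-3-chloro-1-[(4S)-4-hydroxy-6-methylhepta-1,5-dien-2-yl]-4-methylcyclohexan-1-ol | C=C(C[C@H](O)C=C(C)C)[C@@]1(O)CC[C@](C)(Br)[C@@H](Cl)C1 | target

Total step count: 10. Longest linear sequence: 10 steps, from 1.

**Steps most likely to fail**

Step 5. The equilibrium between the two trans-dihalides may not lie far enough on the wanted side, and thermal loss of hydrogen halide may compete.
- The fallback sets out from 7 and comes back at 9. It builds the halogen pattern by substitution instead of rearrangement.
- Epoxidation of 7 with mCPBA (CH2Cl2, NaHCO3) is not expected to be face selective, so the O1-face epoxide F1 is separated.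
- LiCl/AcOH in THF opens F1 at the less hindered secondary carbon with inversion, which gives the trans-chlorohydrin F2 (Cl on C5 opposite to O1, tertiary OH on C4 on the face of O1).
- Me3SiBr in CH2Cl2 then replaces the tertiary hydroxyl by bromide with retention, through participation of the antiperiplanar chlorine (chloronium ion). This gives 9.

Step 9. Three processes threaten this step: poor facial selectivity or low reactivity of the hindered allylsilane under the chiral catalyst, pinacol-type ring expansion of the β-silyl cation next to C1–O, and ionisation of the allylic silyl ether.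
- The fallback sets out from 13 and 14 and comes back at 16. C9 is set by ketone reduction instead of by C–C bond formation.
- BF3·OEt2 (CH2Cl2, −78 °C) gives the C9-epimeric alcohol mixture F3.
- Dess–Martin oxidation (NaHCO3 buffer) gives the cross-conjugated dienone F4.
- Corey–Bakshi–Shibata reduction gives the (9S)-alcohol F5, with the alkenyl arm acting as the large group. The reagents are (R)-2-methyl-CBS-oxazaborolidine [(3aR)-1-methyl-3,3-diphenyltetrahydro-3H-pyrrolo[1,2-c][1,3,2]oxazaborole] and catecholborane in toluene at −78 °C.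
- HF·pyridine then gives 16.

Step 8. The reaction may stall after the first addition through steric hindrance or enolisation. The triethylsilyl group may migrate to the new alkoxide, or the metal may induce loss of the two halogens.
- The fallback sets out from 11 and comes back at 15. It replaces the allylsilane by an aldol/methylenation sequence.
- One equivalent of Me3SiCH2Li (THF/pentane, −78 °C) gives the α-silyl ketone F6, which MeOH protodesilylates to the methyl ketone F7.
- Me3SiOTf/Et3N gives the silyl enol ether F8.
- A Mukaiyama aldol addition to 14 under the same (acyloxy)borane catalyst gives the (9S)-β-silyloxy ketone F9.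
- Tebbe methylenation with Cp2Ti(μ-Cl)(μ-CH2)AlMe2 (toluene/THF, −40 to 0 °C) gives 15.

**Further compounds**
F1 | step 5 | epoxide of 7 at the ring alkene, oxirane oxygen on the face of O1 | O=C1O[C@@H](C(C)(C)C)O[C@@]12CC[C@]3(C)O[C@@H]3C2
F2 | step 5 | (2S,5R,7S,8S)-2-tert-butyl-7-chloro-8-hydroxy-8-methyl-1,3-dioxaspiro[4.5]decan-4-one | O=C1O[C@@H](C(C)(C)C)O[C@@]12CC[C@](C)(O)[C@@H](Cl)C2
F3 | step 9 | 2-[(1R,3S,4S)-4-bromo-3-chloro-4-methyl-1-(triethylsilyloxy)cyclohexyl]-6-methylhepta-1,5-dien-4-ol, both C4 epimers | C=C(CC(O)C=C(C)C)[C@@]1(O[Si](CC)(CC)CC)CC[C@](C)(Br)[C@@H](Cl)C1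
F4 | step 9 | 2-[(1R,3S,4S)-4-bromo-3-chloro-4-methyl-1-(triethylsilyloxy)cyclohexyl]-6-methylhepta-1,5-dien-4-one | C=C(CC(=O)C=C(C)C)[C@@]1(O[Si](CC)(CC)CC)CC[C@](C)(Br)[C@@H](Cl)C1
F5 | step 9 | (4S)-2-[(1R,3S,4S)-4-bromo-3-chloro-4-methyl-1-(triethylsilyloxy)cyclohexyl]-6-methylhepta-1,5-dien-4-ol | C=C(C[C@H](O)C=C(C)C)[C@@]1(O[Si](CC)(CC)CC)CC[C@](C)(Br)[C@@H](Cl)C1
F6 | step 8 | 1-[(1R,3S,4S)-4-bromo-3-chloro-4-methyl-1-(triethylsilyloxy)cyclohexyl]-2-(trimethylsilyl)ethan-1-one | C[Si](C)(C)CC(=O)[C@@]1(O[Si](CC)(CC)CC)CC[C@](C)(Br)[C@@H](Cl)C1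
F7 | step 8 | 1-[(1R,3S,4S)-4-bromo-3-chloro-4-methyl-1-(triethylsilyloxy)cyclohexyl]ethan-1-one | CC(=O)[C@@]1(O[Si](CC)(CC)CC)CC[C@](C)(Br)[C@@H](Cl)C1
F8 | step 8 | trimethylsilyl enol ether of F7 | C=C(O[Si](C)(C)C)[C@@]1(O[Si](CC)(CC)CC)CC[C@](C)(Br)[C@@H](Cl)C1
F9 | step 8 | (3S)-1-[(1R,3S,4S)-4-bromo-3-chloro-4-methyl-1-(triethylsilyloxy)cyclohexyl]-5-methyl-3-(trimethylsilyloxy)hex-4-en-1-one | O=C(C[C@H](O[Si](C)(C)C)C=C(C)C)[C@@]1(O[Si](CC)(CC)CC)CC[C@](C)(Br)[C@@H](Cl)C1
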